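Target comes slowly in this flask, so ask first where the electrophile must end up, then how fast it gets there.

electrophile 0.10 M; free base 0.500 equiv; protonated nucleophile 2.00 equiv; protic impurity 0.0500 M; time 5.0 h

    2 free base → self-condensation product (k1 = 0.0552 M⁻¹ min⁻¹)
    acid set free + free base ⇌ salt of the base (K2 = 84400 M⁻¹, k2 = 1.75 M⁻¹ min⁻¹)
    electrophile + nucleophile → acid set free + target (k3 = 0.637 M⁻¹ min⁻¹)
    nucleophile + acid set free ⇌ protonated nucleophile, settled at all times (K4 = 1.05 × 10⁵ M⁻¹)
    electrophile + protic impurity → quenched substrate (k5 = 1.66 M⁻¹ min⁻¹)

1. part of the electrophile that has reacted at 5.0 h
2. share of the unused nucleophile that is free and not bound as protonated nucleophile, at 5.0 h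

Turn the settings by hand, one after the other. Take the protic impurity first. It eats electrophile one for one and is charged at less than the electrophile, so it is the limiting reagent of that step. The part it claims, 50.0%, is its charge over the electrophile charged: call this the toll. With the protic impurity as charged, electrophile has a half-life of 0.14 h by this step, short against 5.0 h, so I expect the toll to be paid early. While the protic impurity stays below the electrophile, more of it raises the toll, and more electrophile, with the protic impurity held, lowers it.

Next comes the protonated nucleophile. Left to its balance, with nothing else taking acid set free, I reckon it frees about 0.00138 M of nucleophile, and by this balance that amount goes with the square root of the charge. That gives the electrophile a half-life of 13.1 h, far longer than by the protic impurity. If that amount of nucleophile held over 5.0 h, this route would take 11.6% of the charge from what the toll leaves. Free base takes acid set free, so I expect it to act on this term, which is smaller than the toll, and more time acts on the same term.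

My figure is therefore 61.6% reacted. By the same balance I reckon 0.690% of the nucleophile free at the start, and I expect less at the end.

The forecast is lower on conversion, 59.6%, with 0.37% free, holding that “the protonated nucleophile releases only about 1 mM of free nucleophile”.

The flask gives 60.0% reacted and 0.438% free at 5.0 h. Just after the start, the protic impurity uses electrophile faster than the nucleophile does, by a factor of 94, and at 5.00 h the flask holds, in parts of the electrophile charged, 50.0% quenched substrate, beside a toll of 50.0%, against 10.0% target. In the neighbour charged with 0.030 M of protic impurity, the toll is 30.0%, and in parts of its electrophile charged, quenched substrate ends at 30.0%, target at 11.7%, and 41.7% of the electrophile has reacted.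

The constants used here stand for no real mixture; no experiment stands behind them.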